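Start from a one-step world: substrate turns into target, and target just keeps growing.

| flask | substrate | first nucleophile | second nucleophile | capture agent | temperature | remark | time |
|---|---|---|---|---|---|---|---|
| south | 0.051 M | 4 equiv | 1 equiv | 2.55 mM | 20 °C | run made earlier |  |
| east | 0.051 M | 2.7 equiv | 1 equiv | 2.55 mM | 31 °C | run made earlier |  |
| west | 0.051 M | 6 equiv | 1 equiv | 2.55 mM | 20 °C | run made earlier |  |
| north-east | 0.051 M | 4 equiv | 1 equiv | 1.3 mM | 31 °C | run made earlier |  |
| Monday's | 0.051 M (fed, over 4.0 min) | 4.00 equiv | 1.00 equiv | 2.55 mM |  | the addition at 5 °C, then warmed to 25 °C; the feed brings no volume worth counting | 5.0 min |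
| Friday's | 0.051 M | 4.00 equiv | 1.00 equiv | 2.55 mM |  | everything together at the start at 5 °C, warmed to 25 °C at 4.0 min | 5.0 min |
| Tuesday's | 0.051 M | 4.00 equiv | 1.00 equiv | 2.55 mM | 25 °C | everything together at the start | 5.0 min |
| Thursday's | 0.051 M | 4.00 equiv | 1.00 equiv (in portions, 3, over 4.0 min) | 2.55 mM | 25 °C | first portion at the start, last at 4.0 min | 5.0 min |
| Wednesday's | 0.051 M | 4.00 equiv | 1.00 equiv (fed, over 4.0 min) | 2.55 mM | 25 °C | all else is in the flask from the start; the feed brings no volume worth counting | 5.0 min |

| run | time / min | target / % | substrate / % |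
|---|---|---|---|
| south | 0.417 | 13 | 72 |
| south | 0.667 | 21 | 61 |
| south | 1.00 | 21 | 43 |
| south | 2.00 | 16 | 20 |
| south | 3.00 | 13 | 10 |
| south | 5.00 | 3 | 2 |
| east | 0.417 | 23 | 41 |
| east | 1.33 | 13 | 7 |
| east | 2.00 | 9 | 0 |
| east | 3.00 | 3 | 0 |
| east | 5.00 | 0 | 0 |
| east | 6.00 | 0 | 0 |
| west | 0.500 | 18 | 69 |
| west | 0.833 | 20 | 52 |
| west | 1.33 | 18 | 37 |
| west | 2.00 | 12 | 21 |
| west | 4.00 | 3 | 7 |
| west | 6.00 | 0 | 0 |
| north-east | 0.500 | 23 | 33 |
| north-east | 1.50 | 8 | 4 |
| north-east | 3.00 | 0 | 0 |
| north-east | 4.00 | 0 | 0 |
| north-east | 6.00 | 2 | 0 |

(scatter of a reading: 2 percentage points)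

- which flask leads in amount of target, in percent of the substrate charged ("all alike" within 1.5 percentage points) (Monday's / Friday's / Tuesday's / Thursday's / Wednesday's / all alike)
- how much target is there at the end, in percent of the substrate charged: Monday's
- how much target is there at the end, in percent of the substrate charged: Friday's
- how much target is there at the end, in percent of the substrate charged: Tuesday's
- how much target is there at the end, in percent of the substrate charged: Thursday's
- how much target is there at the end, in percent of the substrate charged: Wednesday's



The south run refuses that picture. At 0.667 min it had lost 39.0% of its substrate and held 21% target, yet at 5.00 min it had lost 98.0% and held 3%.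

To clear this up, ask which concentration sets the rate of loss. Compare west with south at 2.00 min: the substrate readings are close, 21% and 20%, but west, charged with 6 equiv of first nucleophile against 4 equiv, holds less target than south, 12% against 16%. So treat target as a middle member that first nucleophile consumes further. With first nucleophile in excess, take this loss as pseudo-first-order, its constant proportional to c(first nucleophile).

Now measure that constant. The first south reading gives target per substrate lost, 0.464, and the substrate readings give a constant of 0.809 min⁻¹. Around south's peak, arrival and loss balance, so the target's loss constant reads 0.930 min⁻¹. In the north-east run, at 31 °C, the substrate constant is 2.11 min⁻¹. Adding the target's observed fall to its arrival between the first two readings gives 2.14 min⁻¹. Since 25 °C lies nearly midway, take the geometric mean: the target's lifetime at 25 °C with this charge is 0.709 min, and it lengthens as c(first nucleophile) falls.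

Use it. Tuesday's, Wednesday's and Thursday's spend 7.05 lifetimes warm, while Monday's and Friday's spend 1.41. Expect the cold-started pair far ahead.

The forecast says the same: 21% for Monday's, 19% for Friday's, 2% for Tuesday's, 3% for Thursday's and 3% for Wednesday's, with Monday's leading. One of its grounds reads “About half the substrate consumed appears as target”.

The lead goes to Monday's, which ends at 19.4% target, against 16.5% in Friday's and 0.798%, 0.866% and 0.877% in Tuesday's, Thursday's and Wednesday's. Monday's also holds 38.7% over-reaction product at 5.00 min.

    substrate → open intermediate (k = 0.0210 s⁻¹, Ea = 75.0 kJ mol⁻¹)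
    first nucleophile + open intermediate → target (k = 5.50 L mol⁻¹ s⁻¹, Ea = 40.0 kJ mol⁻¹)
    second nucleophile + open intermediate → other capture product (k = 1.80 L mol⁻¹ s⁻¹, Ea = 41.0 kJ mol⁻¹)
    open intermediate → solvolysis product (k = 0.320 s⁻¹, Ea = 82.0 kJ mol⁻¹)
    first nucleophile + target → over-reaction product (k = 0.150 L mol⁻¹ s⁻¹, Ea = 41.0 kJ mol⁻¹)
    open intermediate + capture agent → trapped intermediate (k = 1.20 L mol⁻¹ s⁻¹, Ea = 62.0 kJ mol⁻¹)
    (constants at 25 °C)

Reckoned with the lifetime, 24.4% of the target standing at Monday's warming outlasts the warm minute, while Monday's still holds 21.6% substrate at the end.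

Now take a neighbour of Monday's, charged with 0.013 M of substrate at the same equivalents, so that its charged c(first nucleophile) is a quarter of Monday's. Its lifetime becomes 2.78 min, so 69.8% of the target standing at its warming outlasts the warm minute. The computed neighbour ends with 27.2% target, more than Monday's 19.4%, and 12.3% over-reaction product.

The runs were computed on assumed constants; noise was put on by code.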